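The cyclohexene ring of the target hides a mirror plane through C1 and C4: with the alkene and the benzoates removed, C2/C3 and C6/C5 are equivalent arms of a carbinol carbon that bears O1 and the exocyclic C7. The route therefore rests on breaking this symmetry in methyl 1-hydroxycyclohexa-2,5-diene-1-carboxylate, an achiral dienol ester made from benzoic acid by Birch reduction and enolate hydroxylation. One hydroxyl-guided, ligand-controlled oxygen transfer turns only the C2=C3 alkene into an oxirane cis to O1 and fixes C1, C2 and C3 together. The second alkene then takes up O5 and O6, the oxirane is unfolded into the C2 carbinol and the C3=C4 alkene, and the benzoates follow.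

Key step: step 4

Atom labels: C1 is the ring carbon bearing O1 and the exocyclic C7. C2 to C6 follow round the ring so that the target has benzoates on O2, O5 and O7, the alkene at C3=C4 and free hydroxyls on O1 and O6. These labels are kept for every intermediate, and the CIP descriptors in the names refer to them. The target is (1S,2R,5S,6S), with O1, O2, O5 and O6 all on one ring face and C7 on the other.

The route is written for the ligand antipode that epoxidises the alkene labelled C2=C3; a first run shows which of the two this is.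

Remark on the design: the methyl ester stays on C1 until step 7, because it tempers ionisation of the dienol and is not exchanged by the hindered tert-butoxide ligands of the catalyst. O5/O6 are masked as an acetonide so that O2 and O7 can be benzoylated exhaustively, which leaves a single site-selective acylation (O5 against O6) at the end.

Step 1
Reactants: 1 benzoic acid
Product: 2 cyclohexa-2,5-diene-1-carboxylic acid
Conditions: Na, liquid NH3, EtOH, −78 to −33 °C; NH4Cl; aq. HCl
Reagents that add atoms: none
Why: Birch reduction of a benzoate delivers hydrogen to the ipso and para carbons, so the skipped 2,5-diene acid is the expected product and no stereocentre arises.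

Step 2
Reactants: 2 cyclohexa-2,5-diene-1-carboxylic acid; 3 iodomethane
Product: 4 methyl cyclohexa-2,5-diene-1-carboxylate
Conditions: MeI, K2CO3, DMF, 0 °C to rt
Reagents that add atoms: iodomethane, CI
Why: SN2 O-methylation of the carboxylate under weakly basic, non-acidic conditions should leave the skipped diene unconjugated.

Step 3
Reactants: 4 methyl cyclohexa-2,5-diene-1-carboxylate; 5 3-phenyl-2-(phenylsulfonyl)oxaziridine
Product: 7 methyl 1-hydroxycyclohexa-2,5-diene-1-carboxylate, via potassium dienolate 6 (not isolated)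
Conditions: KN(SiMe3)2, THF, −78 °C; then 5, −78 °C; sat. aq. NH4Cl, −78 °C; Et3N-deactivated silica
Reagents that add atoms: 3-phenyl-2-(phenylsulfonyl)oxaziridine, O=S(=O)(N1OC1c1ccccc1)c1ccccc1
Why: Davis oxidation, in which the cross-conjugated potassium ester enolate takes up the electrophilic oxaziridine oxygen at its α-carbon C1, as such dienolates do in alkylation, while a cold neutral quench keeps the tertiary dienol from losing water; C1 is not yet stereogenic.

Step 4
Reactants: 7 methyl 1-hydroxycyclohexa-2,5-diene-1-carboxylate; 8 cumene hydroperoxide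
Product: 9 methyl (1S,2R,3R)-2,3-epoxy-1-hydroxycyclohex-5-ene-1-carboxylate (oxirane oxygen cis to O1)
Conditions: Hf(OtBu)4 (10 mol%), trans-N,N'-dihydroxy-N,N'-bis(diphenylacetyl)cyclohexane-1,2-diamine (11 mol%) of the handedness required for 9, cumene hydroperoxide (1.2 equiv), MgO, 4 Å molecular sieves, toluene, 0 °C
Reagents that add atoms: cumene hydroperoxide, CC(C)(OO)c1ccccc1
Why: Proposed new method: exchange of tert-butoxide on tetravalent hafnium for the O1 alkoxide of 7 and for the hydroperoxide places the metal-bound peroxide beside one of the two enantiotopic alkenes inside the C2-symmetric bishydroxamate pocket, and its distal oxygen is passed to C2=C3 in one concerted step, so the oxirane closes by syn addition without an open intermediate (closest known reaction types: desymmetrising Sharpless epoxidation of divinyl carbinols and hafnium–bishydroxamate epoxidation of tertiary allylic alcohols). The O1–Hf tether fixes the face, so both new C–O bonds form cis to O1 and C2 and C3 are set as a cis-fused pair. The ligand decides which alkene reacts and thereby makes C1 stereogenic. The step needs group selectivity, face selectivity and arrest at the mono-epoxide; the minor mono-epoxide still carries the alkene that the catalyst prefers and should be consumed to the meso bis-epoxide, which should raise enantiopurity at the cost of some material. The ester on C1 destabilises the cyclohexadienyl cation and so should hold back Lewis-acid ionisation and loss of water to methyl benzoate, with MgO as an insoluble acid scavenger.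

Step 5
Reactants: 9 methyl (1S,2R,3R)-2,3-epoxy-1-hydroxycyclohex-5-ene-1-carboxylate; 10 osmium tetroxide
Product: 12 methyl (1S,2R,3R,5S,6S)-2,3-epoxy-1,5,6-trihydroxycyclohexane-1-carboxylate, via TMEDA-bound cyclic osmate ester 11 (not isolated)
Conditions: OsO4 (1.05 equiv), Me2NCH2CH2NMe2 (TMEDA, 1.1 equiv), CH2Cl2, −78 °C; then aq. Na2SO3, THF, rt to 40 °C
Reagents that add atoms: osmium tetroxide, O=[Os](=O)(=O)=O
Why: Hydroxyl-directed dihydroxylation, in which a hydrogen bond from O1–H to an oxo ligand of the OsO4–TMEDA adduct steers the [3+2] addition to the O1 face of C5=C6, so O5 and O6 are set cis to O1, while the oxirane lies on the same face and cannot be opened by the new hydroxyls.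

Step 6
Reactants: 12 methyl (1S,2R,3R,5S,6S)-2,3-epoxy-1,5,6-trihydroxycyclohexane-1-carboxylate; 13 2-methoxypropene
Product: 14 methyl (1R,2R,3R,5S,6S)-2,3-epoxy-1-hydroxy-5,6-(isopropylidenedioxy)cyclohexane-1-carboxylate
Conditions: 2-methoxypropene, pyridinium p-toluenesulfonate (cat.), CH2Cl2, 0 °C
Reagents that add atoms: 2-methoxypropene, C=C(C)OC
Why: Kinetic acetalisation should pick the only secondary–secondary cis-1,2-diol (O5/O6), the hindered tertiary O1 beside the ester being much slower, and the mild pyridinium catalyst spares the oxirane.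

Step 7
Reactants: 14 methyl (1R,2R,3R,5S,6S)-2,3-epoxy-1-hydroxy-5,6-(isopropylidenedioxy)cyclohexane-1-carboxylate
Product: 15 (1R,2R,3R,5S,6S)-2,3-epoxy-1-(hydroxymethyl)-5,6-(isopropylidenedioxy)cyclohexan-1-ol
Conditions: NaBH4, EtOH, 0 °C to rt
Reagents that add atoms: none
Why: Borohydride reduction of an α-hydroxy ester, accelerated by chelation through O1, should give the primary alcohol at C7 without touching the oxirane or the acetal.

Step 8
Reactants: 15 (1R,2R,3R,5S,6S)-2,3-epoxy-1-(hydroxymethyl)-5,6-(isopropylidenedioxy)cyclohexan-1-ol; 16 diphenyl diselenide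
Product: 19 (1R,2R,5S,6S)-1-(hydroxymethyl)-5,6-(isopropylidenedioxy)cyclohex-3-ene-1,2-diol, via hydroxy selenide 17 (not isolated), via selenoxide 18 (not isolated)
Conditions: (PhSe)2 (0.6 equiv), NaBH4, EtOH, rt to 70 °C; then THF, pyridine, 30% aq. H2O2, 0 °C to rt
Reagents that add atoms: none
Why: Selenide opening followed by selenoxide syn-elimination, in which phenylselenolate attacks the oxirane by SN2 at C3, the carbon remote from the quaternary C1, with inversion there and retention at C2, and the selenoxide then eliminates toward the C4 hydrogen and away from the carbinol carbon to give C3=C4.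

Step 9
Reactants: 19 (1R,2R,5S,6S)-1-(hydroxymethyl)-5,6-(isopropylidenedioxy)cyclohex-3-ene-1,2-diol; 20 benzoyl chloride
Product: 21 [(1R,2R,5S,6S)-2-(benzoyloxy)-1-hydroxy-5,6-(isopropylidenedioxy)cyclohex-3-en-1-yl]methyl benzoate
Conditions: BzCl (3 equiv), pyridine, 4-(dimethylamino)pyridine (cat.), CH2Cl2, 0 °C to rt
Reagents that add atoms: benzoyl chloride, O=C(Cl)c1ccccc1
Why: Nucleophile-catalysed acylation should esterify the primary O7 and the secondary allylic O2, whereas the tertiary O1 is too hindered and O5/O6 are masked.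

Step 10
Reactants: 21 [(1R,2R,5S,6S)-2-(benzoyloxy)-1-hydroxy-5,6-(isopropylidenedioxy)cyclohex-3-en-1-yl]methyl benzoate
Product: 22 [(1S,2R,5S,6S)-2-(benzoyloxy)-1,5,6-trihydroxycyclohex-3-en-1-yl]methyl benzoate
Conditions: AcOH/H2O 4:1, 45 °C
Reagents that add atoms: none
Why: Acid-catalysed acetal hydrolysis should release O5–H and O6–H under conditions that leave the benzoates in place.

Step 11
Reactants: 22 [(1S,2R,5S,6S)-2-(benzoyloxy)-1,5,6-trihydroxycyclohex-3-en-1-yl]methyl benzoate; 20 benzoyl chloride
Product: 23 [(1S,2R,5S,6S)-2,5-bis(benzoyloxy)-1,6-dihydroxycyclohex-3-en-1-yl]methyl benzoate (target)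
Conditions: BzCl (1.1 equiv), pyridine, CH2Cl2, −40 to 0 °C
Reagents that add atoms: benzoyl chloride, O=C(Cl)c1ccccc1
Why: Kinetic mono-acylation, in which the allylic O5–H, flanked by the sp2 carbon C4, should react ahead of O6–H, which sits next to the fully substituted C1, while the tertiary O1 does not react.

Compound list
1 | benzoic acid | O=C(O)c1ccccc1 | starting material
2 | cyclohexa-2,5-diene-1-carboxylic acid | O=C(O)C1C=CCC=C1 | intermediate
3 | iodomethane | CI | starting material
4 | methyl cyclohexa-2,5-diene-1-carboxylate | COC(=O)C1C=CCC=C1 | intermediate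
5 | 3-phenyl-2-(phenylsulfonyl)oxaziridine (racemic) | O=S(=O)(N1OC1c1ccccc1)c1ccccc1 | starting material
6 | potassium dienolate of 4 | COC([O-])=C1C=CCC=C1.[K+] | intermediate
7 | methyl 1-hydroxycyclohexa-2,5-diene-1-carboxylate (achiral) | COC(=O)C1(O)C=CCC=C1 | intermediate
8 | cumene hydroperoxide | CC(C)(OO)c1ccccc1 | starting material
9 | methyl (1S,2R,3R)-2,3-epoxy-1-hydroxycyclohex-5-ene-1-carboxylate | COC(=O)[C@@]1(O)[C@@H]2O[C@@H]2CC=C1 | intermediate
10 | osmium tetroxide | O=[Os](=O)(=O)=O | starting material
11 | cyclic O5,O6-osmate ester of 12 with TMEDA on osmium | COC(=O)[C@@]1(O)[C@@H]2O[C@@H]2C[C@H](O3)[C@@H]1O[Os]3(=O)=O.CN(C)CCN(C)C | intermediate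
12 | methyl (1S,2R,3R,5S,6S)-2,3-epoxy-1,5,6-trihydroxycyclohexane-1-carboxylate (O1, oxirane O, O5, O6 all cis) | COC(=O)[C@@]1(O)[C@@H]2O[C@@H]2C[C@H](O)[C@@H]1O | intermediate
13 | 2-methoxypropene | C=C(C)OC | starting material
14 | methyl (1R,2R,3R,5S,6S)-2,3-epoxy-1-hydroxy-5,6-(isopropylidenedioxy)cyclohexane-1-carboxylate | COC(=O)[C@@]1(O)[C@@H]2O[C@@H]2C[C@H](O3)[C@@H]1OC3(C)C | intermediate
15 | (1R,2R,3R,5S,6S)-2,3-epoxy-1-(hydroxymethyl)-5,6-(isopropylidenedioxy)cyclohexan-1-ol | OC[C@@]1(O)[C@@H]2O[C@@H]2C[C@H](O3)[C@@H]1OC3(C)C | intermediate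
16 | diphenyl diselenide | c1ccc(cc1)[Se][Se]c1ccccc1 | starting material
17 | (1R,2S,3S,5S,6S)-1-(hydroxymethyl)-5,6-(isopropylidenedioxy)-3-(phenylselanyl)cyclohexane-1,2-diol (Se trans to O2) | OC[C@@]1(O)[C@H](O)[C@@H]([Se]c2ccccc2)C[C@H](O3)[C@@H]1OC3(C)C | intermediate
18 | Se-oxide of 17 (either configuration at selenium) | OC[C@@]1(O)[C@H](O)[C@@H]([Se](=O)c2ccccc2)C[C@H](O3)[C@@H]1OC3(C)C | intermediate
19 | (1R,2R,5S,6S)-1-(hydroxymethyl)-5,6-(isopropylidenedioxy)cyclohex-3-ene-1,2-diol | OC[C@@]1(O)[C@H](O)C=C[C@H](O3)[C@@H]1OC3(C)C | intermediate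
20 | benzoyl chloride | O=C(Cl)c1ccccc1 | starting material
21 | [(1R,2R,5S,6S)-2-(benzoyloxy)-1-hydroxy-5,6-(isopropylidenedioxy)cyclohex-3-en-1-yl]methyl benzoate | O=C(OC[C@@]1(O)[C@H](OC(=O)c2ccccc2)C=C[C@H](O3)[C@@H]1OC3(C)C)c1ccccc1 | intermediate
22 | [(1S,2R,5S,6S)-2-(benzoyloxy)-1,5,6-trihydroxycyclohex-3-en-1-yl]methyl benzoate | O=C(OC[C@@]1(O)[C@H](OC(=O)c2ccccc2)C=C[C@H](O)[C@@H]1O)c1ccccc1 | intermediate
23 | [(1S,2R,5S,6S)-2,5-bis(benzoyloxy)-1,6-dihydroxycyclohex-3-en-1-yl]methyl benzoate | O=C(OC[C@@]1(O)[C@H](OC(=O)c2ccccc2)C=C[C@H](OC(=O)c2ccccc2)[C@@H]1O)c1ccccc1 | target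

Total step count: 11. Longest linear sequence: 11 steps (the route is linear from benzoic acid).

Steps most likely to fail

Step 4. The catalyst may discriminate poorly between the two enantiotopic alkenes, or its Lewis acidity may trigger loss of water from the dienol and aromatisation. The fallback uses known chemistry, sets out from 7 and comes back at 12. VO(acac)2 (cat.) with tBuOOH (1 equiv) in CH2Cl2 at 0 °C, the classical hydroxyl-directed epoxidation of cyclic allylic alcohols, should give the syn mono-epoxide as a racemate, that is 9 together with its mirror image methyl (1R,2S,3S)-2,3-epoxy-1-hydroxycyclohex-5-ene-1-carboxylate F1. Dihydroxylation as in step 5 would pass through 11 and the mirror-image osmate ester F2 and give 12 together with its enantiomer methyl (1R,2S,3S,5R,6R)-2,3-epoxy-1,5,6-trihydroxycyclohexane-1-carboxylate F3. Acylation of the least hindered hydroxyl O5 with (1S)-camphanoyl chloride (pyridine, CH2Cl2, −20 °C) should turn the pair into two diastereomers, the O5 camphanate of 12 F4 and the O5 camphanate of its enantiomer F5, to be separated by chromatography or crystallisation. K2CO3 in MeOH then removes the auxiliary from F4 and returns 12 as one enantiomer.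

Step 5. Hydrogen-bond guidance may be too weak, because O1–H can also bind the neighbouring ester carbonyl, so that osmylation drifts to the ester face. The fallback sets out from 9 and comes back at 15; it removes the carbonyl before the dihydroxylation and puts a bulky group on the wrong face. NaBH4 in EtOH should reduce 9 to (1R,2R,3R)-2,3-epoxy-1-(hydroxymethyl)cyclohex-5-en-1-ol F6, and tBuMe2SiCl with imidazole in DMF should silylate only the primary O7 to give the O7 tert-butyldimethylsilyl ether of that diol F7. OsO4 with TMEDA in CH2Cl2 at −78 °C, now guided by an O1–H that has no internal acceptor and faced by the silyloxymethyl group on the other side, should add from the O1 face through the TMEDA-bound osmate ester F8 and, after aq. Na2SO3, give (1S,2R,3R,5S,6S)-1-[(tert-butyldimethylsilyloxy)methyl]-2,3-epoxycyclohexane-1,5,6-triol F9. 2-Methoxypropene with pyridinium p-toluenesulfonate gives the O5,O6-acetonide of that triol F10, and Bu4NF in THF frees O7 to give 15.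

Step 11. Site selectivity may be lost, with acylation at O6, at both hydroxyls, or benzoyl migration between O5 and O6. The fallback sets out from 22 and comes back at 23; it replaces steric control by the stereoelectronic opening of a cyclic orthoester. Trimethyl orthobenzoate with 10-camphorsulfonic acid (cat.) in CH2Cl2 should tie O5 and O6 into the cyclic O5,O6 methoxy(phenyl)methylene orthoester of 22 F11. Brief treatment with 80% aqueous AcOH at rt then opens it; such cis-fused orthoesters collapse to the ester on the axial oxygen, which in the half-chair that keeps C7 equatorial is the allylic O5, so 23 should result.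

Further compounds
F1 | step 4 | methyl (1R,2S,3S)-2,3-epoxy-1-hydroxycyclohex-5-ene-1-carboxylate (enantiomer of 9) | COC(=O)[C@]1(O)[C@H]2O[C@H]2CC=C1
F2 | step 4 | cyclic O5,O6-osmate ester of F3 with TMEDA on osmium (enantiomer of 11) | COC(=O)[C@]1(O)[C@H]2O[C@H]2C[C@@H](O3)[C@H]1O[Os]3(=O)=O.CN(C)CCN(C)C
F3 | step 4 | methyl (1R,2S,3S,5R,6R)-2,3-epoxy-1,5,6-trihydroxycyclohexane-1-carboxylate (enantiomer of 12) | COC(=O)[C@]1(O)[C@H]2O[C@H]2C[C@@H](O)[C@H]1O
F4 | step 4 | O5 (1S,4R)-camphanate of 12 | COC(=O)[C@@]1(O)[C@@H]2O[C@@H]2C[C@H](OC(=O)[C@@]34CC[C@@](C)(C(=O)O3)C4(C)C)[C@@H]1O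
F5 | step 4 | O5 (1S,4R)-camphanate of F3 | COC(=O)[C@]1(O)[C@H]2O[C@H]2C[C@@H](OC(=O)[C@@]34CC[C@@](C)(C(=O)O3)C4(C)C)[C@H]1O
F6 | step 5 | (1R,2R,3R)-2,3-epoxy-1-(hydroxymethyl)cyclohex-5-en-1-ol | OC[C@@]1(O)[C@@H]2O[C@@H]2CC=C1
F7 | step 5 | (1R,2R,3R)-1-[(tert-butyldimethylsilyloxy)methyl]-2,3-epoxycyclohex-5-en-1-ol | CC(C)(C)[Si](C)(C)OC[C@@]1(O)[C@@H]2O[C@@H]2CC=C1
F8 | step 5 | cyclic O5,O6-osmate ester of F9 with TMEDA on osmium | CC(C)(C)[Si](C)(C)OC[C@@]1(O)[C@@H]2O[C@@H]2C[C@H](O3)[C@@H]1O[Os]3(=O)=O.CN(C)CCN(C)C
F9 | step 5 | (1S,2R,3R,5S,6S)-1-[(tert-butyldimethylsilyloxy)methyl]-2,3-epoxycyclohexane-1,5,6-triol | CC(C)(C)[Si](C)(C)OC[C@@]1(O)[C@@H]2O[C@@H]2C[C@H](O)[C@@H]1O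
F10 | step 5 | (1R,2R,3R,5S,6S)-1-[(tert-butyldimethylsilyloxy)methyl]-2,3-epoxy-5,6-(isopropylidenedioxy)cyclohexan-1-ol | CC(C)(C)[Si](C)(C)OC[C@@]1(O)[C@@H]2O[C@@H]2C[C@H](O3)[C@@H]1OC3(C)C
F11 | step 11 | cyclic O5,O6 methoxy(phenyl)methylene orthoester of 22 (either configuration at the orthoester carbon) | O=C(OC[C@@]1(O)[C@H](OC(=O)c2ccccc2)C=C[C@H](O3)[C@@H]1OC3(OC)c1ccccc1)c1ccccc1
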